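Chamigrane numbering is used throughout (chamigrane = 3,7,11,11-tetramethylspiro[5.5]undecane: spiro C6, ring B C1–C5, ring A C7–C11, C14 = the carbon on C7).
Retrosynthesis: C7=C14 goes back to a C14 allylic alcohol and a C7-methyl enone, C9–OAc and C10–Br to the C9 ketone, C3–Cl to the C3–O bond of a C3–O–C7 ether, and that ether with C2–Br to the C2=C3 alkene plus a C7 hydroxyl. The skeleton is then cut at C7–C14 (methyl addition), C2=C3 (metathesis), C6–C1 (allylation) and C6–C5 (alkylation), back to dimedone.
Forward: ring A is dimedone; ring B closes by metathesis on the quaternary C6; a temporary oxygen bridge C7–O–C3 is closed in the key step and opened again in the next step.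
Feature used: C7 is bonded to spiro C6 and therefore stands over one face of ring B, 1,4 to C3. An oxygen on C7 reaches C3 only on that face, through a boat of ring B, which forces bromine onto the opposite (C11) face at C2.
Stereochemistry: C6 from a Pd/PHOX decarboxylative allylation; C2 and C3 from C6 through the tethered bromoetherification, with C3–O then exchanged for C3–Cl with retention. C9 comes from a CBS reduction of a C10 gem-dibromo enone and C10 from C9 by anti hydrogen transfer to the bromo radical, because ring B (C1 and C5 nearly mirror-related as seen from ring A) cannot steer reagents on ring A.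

Key step: step 8

Assumption: the Pd/PHOX allylation is taken to follow the sense of induction usual for 2-alkylcyclohexanone enolates, which calls for the (R)-ligand to reach (S)-10; should the sense be inverted on this substrate, the (S)-ligand is used.
Convention: steps 7–9 carry both C7 epimers (the 7S epimer is drawn), which merge in step 10; reagents that donate atoms are numbered like starting materials, water is not.

Step 1
Reactants: 1 dimedone; 2 2-methylpropan-1-ol (isobutanol)
Product: 3 3-isobutoxy-5,5-dimethylcyclohex-2-en-1-one
Conditions: i-BuOH, TsOH·H2O (cat.), PhMe, reflux, Dean–Stark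
Reagents that add atoms: isobutanol (2), CC(C)CO
Why: Acid-catalysed enol etherification of the cyclic 1,3-dione with azeotropic removal of water gives the vinylogous ester, which masks C9 and leaves C7 as the only carbonyl; no stereocenter is formed.

Step 2
Reactants: 4 4-bromo-2-methylbut-1-ene; 5 sodium iodide
Product: 6 4-iodo-2-methylbut-1-ene
Conditions: NaI, acetone, reflux
Reagents that add atoms: sodium iodide (5), [Na+].[I-]
Why: Finkelstein halide exchange (SN2, driven by precipitation of NaBr from acetone) provides the iodide, which should alkylate the hindered enolate of step 3 faster than it eliminates.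

Step 3
Reactants: 3 3-isobutoxy-5,5-dimethylcyclohex-2-en-1-one; 6 4-iodo-2-methylbut-1-ene
Product: 7 rac-3-isobutoxy-5,5-dimethyl-6-(3-methylbut-3-en-1-yl)cyclohex-2-en-1-one
Conditions: LDA, THF, −78 °C; then 6, −78 °C → rt
Reagents that add atoms: 4-iodo-2-methylbut-1-ene (6), C=C(C)CCI
Why: Kinetic α′-deprotonation of the vinylogous ester next to the gem-dimethyl carbon and SN2 alkylation of the lithium enolate attach the future C5–C4–C3 arm; the stereocenter formed is racemic and is erased by enolisation in step 4.

Step 4
Reactants: 7 rac-3-isobutoxy-5,5-dimethyl-6-(3-methylbut-3-en-1-yl)cyclohex-2-en-1-one; 8 allyl chloroformate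
Product: 9 allyl 5-isobutoxy-3,3-dimethyl-2-(3-methylbut-3-en-1-yl)cyclohexa-1,5-dien-1-yl carbonate
Conditions: LDA, TMEDA, THF, −78 °C; then ClCO2allyl, −78 °C
Reagents that add atoms: allyl chloroformate (8), C=CCOC(Cl)=O
Why: The fully substituted lithium enolate, loosened by TMEDA, is acylated on oxygen by the chloroformate to give the allyl enol carbonate, the substrate for decarboxylative allylation; the product has no stereocenter.

Step 5
Reactants: 9 allyl enol carbonate
Product: 10 (S)-6-allyl-3-isobutoxy-5,5-dimethyl-6-(3-methylbut-3-en-1-yl)cyclohex-2-en-1-one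
Conditions: Pd2(dba)3 (2.5 mol%), (R)-(CF3)3-t-BuPHOX (6 mol%), PhMe, 30 °C
Reagents that add atoms: none
Why: Pd-catalysed decarboxylative asymmetric allylic alkylation (Tsuji allylation with a PHOX ligand): oxidative addition and loss of CO2 give an allyl-palladium enolate that forms the C6–C1 bond within the chiral pocket, the electron-poor ligand being needed for a quaternary carbon next to CMe2 and its (R)-configuration selecting the enolate face that leads to (S)-C6.

Step 6
Reactants: 10 (S)-allyl ketone
Product: 11 (6S)-9-isobutoxy-3,11,11-trimethylspiro[5.5]undeca-2,8-dien-7-one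
Conditions: Grubbs II (5 mol%), CH2Cl2, 40 °C
Reagents that add atoms: none
Why: Ring-closing olefin metathesis of the monosubstituted and the 1,1-disubstituted alkene closes ring B as the trisubstituted C2=C3 cyclohexene with loss of ethene and leaves C6 untouched.

Step 7
Reactants: 11 spiro vinylogous ester; 12 methyllithium
Product: 14 (6S,7S)-7-hydroxychamigr-2-en-9-one (C7 epimers; 7S drawn), via carbinol enol ether 13 (not isolated)
Conditions: MeLi, CeCl3, THF, −78 °C; then AcOH/NaOAc buffer (pH 5), THF–H2O, 0 °C → rt
Reagents that add atoms: methyllithium (12), [Li]C; water, O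
Why: Organocerium 1,2-addition to the hindered vinylogous-ester carbonyl is followed by enol ether hydrolysis under general-acid (buffer) catalysis, where rate-limiting C8 protonation is helped by the buffer acid while ionisation of the tertiary allylic alcohol (the Stork–Danheiser path to the enone) would need strong acid; C7 forms without control as both epimers, which is harmless because either cyclises in step 8 and C7 becomes sp2 again in step 10.

Step 8
Reactants: 14 7-hydroxychamigr-2-en-9-one; 15 N-bromosuccinimide
Product: 16 (2R,3R,6S,7S)-2-bromo-3,7-epoxychamigran-9-one (bridged bromo ether C3–O–C7; C7 epimers; 7S drawn)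
Conditions: NBS (1.1 equiv), CH2Cl2, 0 °C → rt, dark
Reagents that add atoms: N-bromosuccinimide (15), O=C1CCC(=O)N1Br
Why: NBS forms bromonium ions reversibly on both faces of the C2=C3 alkene, but only the one on the C11 face can be captured, because the C7 hydroxyl is anchored through spiro C6 over the C7 face and attacks tertiary C3 from there while the C3–Br bond breaks anti (Curtin–Hammett funnelling through the one productive ion). The closest known reaction type is the NBS bromoetherification of α-terpineol-type δ-hydroxy cyclohexenes to 2-bromo-1,8-cineoles. One ring closes, the six-membered ether O–C3–C4–C5–C6–C7 (6-exo when counted through C4–C5, 6-endo through C1–C2), across a boat of ring B to give the 2-oxabicyclo[2.2.2]octane. C3 (oxygen on the C7 face) is fixed by the tether and thereby by C6; C2 (bromine on the C11 face) follows from the anti opening of the bromonium ion. The step needs attack at C3 and not at C2, which the Markovnikov preference for the tertiary carbon and the strain of the alternative 6-oxabicyclo[3.2.1]octane should secure, and it needs the oxygen on one face only, which the attachment of C7 to C6 guarantees. Either C7 epimer can place C7–O equatorial on ring A (anti to C6–C11), so both should cyclise, and the ketone is inert to NBS under these conditions.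

Step 9
Reactants: 16 bridged bromo ether; 17 titanium tetrachloride
Product: 18 (2R,3R,6S,7S)-2-bromo-3-chloro-7-hydroxychamigran-9-one (C7 epimers; 7S drawn)
Conditions: TiCl4 (1.5 equiv), CH2Cl2, −78 → −30 °C; then H2O
Reagents that add atoms: titanium tetrachloride (17), Cl[Ti](Cl)(Cl)Cl
Why: Lewis-acid cleavage of a tertiary ether to the chloride with neighbouring-group participation: TiCl4, chelated by the ether and C9 carbonyl oxygens, ionises the C3–O bond with help from the C2 bromine that the boat holds anti-periplanar, and chloride from titanium opens the C11-face bromonium ion at C3 on the face the oxygen leaves, so C3 is substituted with overall retention (double inversion) and C2 is unchanged.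

Step 10
Reactants: 18 chloro bromo aldol
Product: 19 (2R,3R,6S)-2-bromo-3-chlorochamigr-7-en-9-one
Conditions: TsOH·H2O (10 mol%), PhH, 60 °C
Reagents that add atoms: none
Why: Acid-catalysed dehydration of the tertiary aldol (the closing stage of an aldol condensation) gives the conjugated C7=C8 enone, the thermodynamic alkene isomer, and removes the C7 stereocenter so that both epimer series converge.

Step 11
Reactants: 19 chloro bromo enone; 15 N-bromosuccinimide
Product: 21 (2R,3R,6R)-2,10,10-tribromo-3-chlorochamigr-7-en-9-one, via monobromo enone 20 (not isolated)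
Conditions: LiHMDS (1.1 equiv), THF, −78 °C, then NBS (1.1 equiv); second cycle LiHMDS/NBS (1.2 equiv each), −78 °C; aq. NH4Cl
Reagents that add atoms: N-bromosuccinimide (15), O=C1CCC(=O)N1Br
Why: Kinetic enolisation of the enone is possible only toward C10 on the α′ side and two successive enolate brominations (via the monobromide) give the gem-dibromide, which is chosen on purpose: seen from ring A the two arms C1 and C5 of ring B are nearly mirror images, so a single C10–Br would form without control, whereas CBr2 is no stereocenter and defers the choice to steps 12 and 14.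

Step 12
Reactants: 21 gem-dibromo enone
Product: 22 (2R,3R,6R,9S)-2,10,10-tribromo-3-chlorochamigr-7-en-9-ol
Conditions: (R)-Me-CBS (0.2 equiv), catecholborane (2 equiv), PhMe, −78 → −30 °C
Reagents that add atoms: none
Why: Corey–Bakshi–Shibata reduction under reagent control: the carbonyl binds the catalyst anti to the very bulky CBr2–CMe2 flank (the trihalomethyl ketone case), so the (R)-catalyst should deliver hydride to the face that gives the 9S carbinol independently of ring B, and catecholborane does not reduce the s-trans cyclic enone in the 1,4 sense.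

Step 13
Reactants: 22 dibromo carbinol; 23 acetic anhydride
Product: 24 (2R,3R,6R,9S)-2,10,10-tribromo-3-chlorochamigr-7-en-9-yl acetate
Conditions: Ac2O, DMAP (0.2 equiv), pyridine, rt → 40 °C
Reagents that add atoms: acetic anhydride (23), CC(=O)OC(C)=O
Why: DMAP-catalysed acetylation (nucleophilic catalysis via the N-acetylpyridinium ion) esterifies the hindered secondary alcohol without affecting any stereocenter.

Step 14
Reactants: 24 gem-dibromo acetate
Product: 25 (2R,3R,6R,9S,10R)-2,10-dibromo-3-chlorochamigr-7-en-9-yl acetate
Conditions: Bu3SnH (1.05 equiv), Et3B (0.2 equiv), air, PhMe, −78 °C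
Reagents that add atoms: none
Why: Radical-chain tin hydride monoreduction of a gem-dibromide: the weaker CBr2 bond is abstracted in preference to the secondary C2–Br bond at low temperature, and the planar α-bromo radical at C10 takes hydrogen on the face anti to the neighbouring pseudoaxial C9 acetoxy group (and to the syn-axial C11 methyl), which leaves Br cis to OAc and sets C10 as R.

Step 15
Reactants: 25 bromo acetate; 26 tert-butyl hydroperoxide
Product: 27 (2R,3R,6R,9S,10R)-2,10-dibromo-3-chloro-14-hydroxychamigr-7-en-9-yl acetate
Conditions: SeO2 (0.3 equiv), t-BuOOH (3 equiv), CH2Cl2, rt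
Reagents that add atoms: tert-butyl hydroperoxide (26), CC(C)(C)OO
Why: Selenium dioxide allylic oxidation (ene reaction then [2,3]-sigmatropic shift, SeO2 recycled by t-BuOOH) can use only the C14 methyl, the sole allylic C–H position on the more substituted alkene terminus, since C6 is quaternary and C9 lies on the other terminus and already bears the acetate; no stereocenter is touched.

Step 16
Reactants: 27 C14 allylic alcohol
Product: 30 (2R,3R,6R,9S,10R)-2,10-dibromo-3-chlorochamigr-7(14)-en-9-yl acetate, via allylic sulfonylhydrazine 28 (not isolated), via allylic diazene 29 (not isolated)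
Conditions: PPh3, DEAD, 2-nitrobenzenesulfonylhydrazide (NBSH), N-methylmorpholine, −30 → 23 °C
Reagents that add atoms: none
Why: Reductive 1,3-transposition of a primary allylic alcohol: Mitsunobu substitution by the sulfonylhydrazide, loss of 2-nitrobenzenesulfinic acid on warming and retro-ene loss of N2 from the allylic diazene deliver hydrogen to C8 and move the double bond to the exocyclic C7=C14 position, with all five stereocenters unchanged.

Compound list
1 | dimedone (5,5-dimethylcyclohexane-1,3-dione) | CC1(C)CC(=O)CC(=O)C1 | starting material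
2 | 2-methylpropan-1-ol (isobutanol) | CC(C)CO | starting material
3 | 3-isobutoxy-5,5-dimethylcyclohex-2-en-1-one | CC(C)COC1=CC(=O)CC(C)(C)C1 | intermediate
4 | 4-bromo-2-methylbut-1-ene | C=C(C)CCBr | starting material
5 | sodium iodide | [Na+].[I-] | starting material
6 | 4-iodo-2-methylbut-1-ene | C=C(C)CCI | intermediate
7 | rac-3-isobutoxy-5,5-dimethyl-6-(3-methylbut-3-en-1-yl)cyclohex-2-en-1-one | CC(C)COC1=CC(=O)C(CCC(C)=C)C(C)(C)C1 | intermediate
8 | allyl chloroformate | C=CCOC(Cl)=O | starting material
9 | allyl 5-isobutoxy-3,3-dimethyl-2-(3-methylbut-3-en-1-yl)cyclohexa-1,5-dien-1-yl carbonate | C=CCOC(=O)OC1=C(CCC(C)=C)C(C)(C)CC(OCC(C)C)=C1 | intermediate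
10 | (S)-6-allyl-3-isobutoxy-5,5-dimethyl-6-(3-methylbut-3-en-1-yl)cyclohex-2-en-1-one | O=C1C=C(OCC(C)C)CC(C)(C)[C@@]1(CC=C)CCC(C)=C | intermediate
11 | (6S)-9-isobutoxy-3,11,11-trimethylspiro[5.5]undeca-2,8-dien-7-one | O=C1C=C(OCC(C)C)CC(C)(C)[C@@]12CCC(C)=CC2 | intermediate
12 | methyllithium | [Li]C | starting material
13 | (6S,7S)-9-isobutoxychamigra-2,8-dien-7-ol (formed together with its 7R epimer) | C[C@]1(O)C=C(OCC(C)C)CC(C)(C)[C@@]12CCC(C)=CC2 | intermediate (not isolated)
14 | (6S,7S)-7-hydroxychamigr-2-en-9-one (together with its 7R epimer) | C[C@]1(O)CC(=O)CC(C)(C)[C@@]12CCC(C)=CC2 | intermediate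
15 | N-bromosuccinimide | O=C1CCC(=O)N1Br | starting material
16 | (2R,3R,6S,7S)-2-bromo-3,7-epoxychamigran-9-one, ether bridge C3–O–C7, Br anti to O (together with its 7R epimer) | C[C@]12CC(=O)CC(C)(C)[C@@]13CC[C@@](C)(O2)[C@H](Br)C3 | intermediate
17 | titanium tetrachloride | Cl[Ti](Cl)(Cl)Cl | starting material
18 | (2R,3R,6S,7S)-2-bromo-3-chloro-7-hydroxychamigran-9-one (together with its 7R epimer) | C[C@]1(O)CC(=O)CC(C)(C)[C@@]12CC[C@@](C)(Cl)[C@H](Br)C2 | intermediate
19 | (2R,3R,6S)-2-bromo-3-chlorochamigr-7-en-9-one | CC1=CC(=O)CC(C)(C)[C@@]12CC[C@@](C)(Cl)[C@H](Br)C2 | intermediate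
20 | (2R,3R,6R)-2,10-dibromo-3-chlorochamigr-7-en-9-one, both C10 epimers (10R drawn) | CC1=CC(=O)[C@H](Br)C(C)(C)[C@@]12CC[C@@](C)(Cl)[C@H](Br)C2 | intermediate (not isolated)
21 | (2R,3R,6R)-2,10,10-tribromo-3-chlorochamigr-7-en-9-one | CC1=CC(=O)C(Br)(Br)C(C)(C)[C@@]12CC[C@@](C)(Cl)[C@H](Br)C2 | intermediate
22 | (2R,3R,6R,9S)-2,10,10-tribromo-3-chlorochamigr-7-en-9-ol | CC1=C[C@H](O)C(Br)(Br)C(C)(C)[C@@]12CC[C@@](C)(Cl)[C@H](Br)C2 | intermediate
23 | acetic anhydride | CC(=O)OC(C)=O | starting material
24 | (2R,3R,6R,9S)-2,10,10-tribromo-3-chlorochamigr-7-en-9-yl acetate | CC1=C[C@H](OC(C)=O)C(Br)(Br)C(C)(C)[C@@]12CC[C@@](C)(Cl)[C@H](Br)C2 | intermediate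
25 | (2R,3R,6R,9S,10R)-2,10-dibromo-3-chlorochamigr-7-en-9-yl acetate (Br and OAc cis) | CC1=C[C@H](OC(C)=O)[C@H](Br)C(C)(C)[C@@]12CC[C@@](C)(Cl)[C@H](Br)C2 | intermediate
26 | tert-butyl hydroperoxide | CC(C)(C)OO | starting material
27 | (2R,3R,6R,9S,10R)-2,10-dibromo-3-chloro-14-hydroxychamigr-7-en-9-yl acetate | OCC1=C[C@H](OC(C)=O)[C@H](Br)C(C)(C)[C@@]12CC[C@@](C)(Cl)[C@H](Br)C2 | intermediate
28 | N-(C14-chamigrenylmethyl)-N-(2-nitrobenzenesulfonyl)hydrazine derived from 27 | NN(CC1=C[C@H](OC(C)=O)[C@H](Br)C(C)(C)[C@@]12CC[C@@](C)(Cl)[C@H](Br)C2)S(=O)(=O)c1ccccc1[N+](=O)[O-] | intermediate (not isolated)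
29 | C14 allylic monoalkyl diazene derived from 28 | N=NCC1=C[C@H](OC(C)=O)[C@H](Br)C(C)(C)[C@@]12CC[C@@](C)(Cl)[C@H](Br)C2 | intermediate (not isolated)
30 | (2R,3R,6R,9S,10R)-2,10-dibromo-3-chlorochamigr-7(14)-en-9-yl acetate | C=C1C[C@H](OC(C)=O)[C@H](Br)C(C)(C)[C@@]12CC[C@@](C)(Cl)[C@H](Br)C2 | target

Total step count: 16. Longest linear sequence: 15 steps (steps 1 and 3–16 from dimedone; step 2 is a one-step side branch).

Steps most likely to fail

1. Step 9. What may go wrong: heterolysis of the other tertiary C–O bond (C7–O), or separation of the bromonium/titanate ion pair before chloride is handed over, so that ring B leaves the boat and C3 is chlorinated without facial control, eliminated, or suffers a 1,2-bromine shift. Fallback, from 16 back to 19: the order of the two events is reversed. Warming 16 with catalytic TsOH in benzene should break C7–O by acid-catalysed β-elimination (retro-oxa-Michael) and give the bromohydrin enone (2R,3R,6S)-2-bromo-3-hydroxychamigr-7-en-9-one F1. F1 is then treated with SOCl2 in Et2O without base (or dry HCl in CH2Cl2), so that the tertiary chlorosulfite ionises through the C2-bromine-bridged cation and chloride returns at C3 with retention. This gives 19.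

2. Step 14. What may go wrong: competing abstraction of the ring-B bromine at C2 (followed by loss of the vicinal chlorine), a second reduction at C10, or hydrogen transfer on the face syn to the acetate. Fallback, from 19 back to 25, without a radical step: the bromination of step 11 is stopped after one LiHMDS/NBS cycle and the monobromide 20 is isolated as both C10 epimers. (R)-Me-CBS/catecholborane should reduce both with the same facial sense at C9: the 10R epimer gives the cis bromohydrin (2R,3R,6R,9S,10R)-2,10-dibromo-3-chlorochamigr-7-en-9-ol F2 and the 10S epimer gives the trans bromohydrin (2R,3R,6R,9S,10S)-2,10-dibromo-3-chlorochamigr-7-en-9-ol F3. These are true diastereomers within ring A and should be separable by chromatography; F3 can be returned to 20 by oxidation and base equilibration at C10. Acetylation of F2 (Ac2O, DMAP, pyridine) gives 25.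

3. Step 7. What may go wrong: ionisation of the tertiary allylic alcohol and dehydration outrunning the enol ether hydrolysis, so that the C7 oxygen is lost as water. Fallback, from 11 back to 14: the transposition is allowed to go to completion and the oxygen is put back. MeLi/CeCl3 addition to 11 gives 13, and work-up with 1 M HCl gives the dienone (6S)-chamigra-2,7-dien-9-one F4. Alkaline hydrogen peroxide (H2O2, NaOH, MeOH, 0 °C; Weitz–Scheffer epoxidation) should attack only the electron-poor C7=C8 bond and give the epoxy ketone (6S,7R,8R)-7,8-epoxychamigr-2-en-9-one F5 (either epoxide face serves). SmI2 (THF/MeOH, −90 °C) then cleaves the Cα–O bond (C8–O) reductively to give 14 as its C7 epimers.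

Further compounds
F1 | step 9 | (2R,3R,6S)-2-bromo-3-hydroxychamigr-7-en-9-one | CC1=CC(=O)CC(C)(C)[C@@]12CC[C@@](C)(O)[C@H](Br)C2
F2 | step 14 | (2R,3R,6R,9S,10R)-2,10-dibromo-3-chlorochamigr-7-en-9-ol | CC1=C[C@H](O)[C@H](Br)C(C)(C)[C@@]12CC[C@@](C)(Cl)[C@H](Br)C2
F3 | step 14 | (2R,3R,6R,9S,10S)-2,10-dibromo-3-chlorochamigr-7-en-9-ol | CC1=C[C@H](O)[C@@H](Br)C(C)(C)[C@@]12CC[C@@](C)(Cl)[C@H](Br)C2
F4 | step 7 | (6S)-chamigra-2,7-dien-9-one | CC1=CC(=O)CC(C)(C)[C@@]12CCC(C)=CC2
F5 | step 7 | (6S,7R,8R)-7,8-epoxychamigr-2-en-9-one | C[C@]12O[C@H]1C(=O)CC(C)(C)[C@@]23CCC(C)=CC3
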